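Ring A of kushenol G carries oxygen at C5, C7 and C8a, so C8a and C7 are acceptor carbons and C6 and C8 are donor carbons. The route uses this alternation by cutting C8–C8a and C6–C7. A 2-aryl-5-(1-silyloxyvinyl)pyran-4-one supplies C8a, C4a, C5 and C6 as a push–pull diene. A limonene-derived silyl ynol ether, which already holds the (R)-configured hydrated lavandulyl chain, supplies C7 and C8. One operation (cycloaddition, then DDQ) joins both halves and forms the fully oxygenated ring A of the flavone. Both partners are made by known chemistry; C3 hydroxylation and deprotection finish the synthesis.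

Key step: step 11

Remark on the chemistry: the limonene epoxide and the dihydro cycloadduct form as isomer mixtures at centres that the same step destroys, so their SMILES leave those centres undefined; the (R) side-chain stereocentre is taken unchanged from (R)-limonene.

Step 1
Reactants: 1 acetylacetone; 2 N,N-dimethylformamide dimethyl acetal
Product: 3 3-[(dimethylamino)methylidene]pentane-2,4-dione
Conditions: neat, 80 °C
Reagents that add atoms: none
Why: Condensation of the active methylene group of a 1,3-diketone with an amide acetal (enaminone formation) is a standard reaction driven by loss of methanol.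

Step 2
Reactants: 4 2,4-dihydroxybenzoic acid
Product: 6 2,4-bis(methoxymethoxy)benzoic acid, via MOM ester 5 (not isolated)
Conditions: NaH (3.3 equiv), MOMCl (3.3 equiv), DMF, 0 °C → rt; then NaOH (2 M aq), MeOH, rt; 1 M HCl to pH 4, 0 °C
Reagents that add atoms: chloromethyl methyl ether (MOMCl), COCCl
Why: Williamson-type O-alkylation of both phenoxides and the carboxylate followed by saponification of the labile MOM ester should give the acid, since aryl MOM ethers are stable to hydroxide and to brief cold acidification.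

Step 3
Reactants: 6 2,4-bis(methoxymethoxy)benzoic acid; 3 3-[(dimethylamino)methylidene]pentane-2,4-dione
Product: 9 5-acetyl-2-[2,4-bis(methoxymethoxy)phenyl]-4H-pyran-4-one, via acyl chloride 7 (not isolated), via aroylated enaminotrione 8 (not isolated)
Conditions: Ghosez reagent, CH2Cl2, 0 °C → rt; separately 3, LiN(SiMe3)2 (2.5 equiv), THF, −78 °C; combine, −78 → −20 °C; then AcOH, 40 °C
Reagents that add atoms: none
Why: Neutral acid chloride formation spares the MOM ethers, the methyl enolate of the vinylogous amide undergoes Claisen-type C-aroylation (the extra base absorbs the acidic 1,3-diketone), and acid then drives addition–elimination of the aroyl enol oxygen at the enaminone carbon with loss of dimethylamine, which is the established route from 2-(aminomethylene)-1,3-dicarbonyl compounds to 3-acyl-4-pyranones.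

Step 4
Reactants: 9 5-acetyl-2-[2,4-bis(methoxymethoxy)phenyl]-4H-pyran-4-one
Product: 10 2-[2,4-bis(methoxymethoxy)phenyl]-5-{1-[(triisopropylsilyl)oxy]ethenyl}-4H-pyran-4-one
Conditions: TIPSOTf, Et3N, CH2Cl2, −78 → 0 °C
Reagents that add atoms: triisopropylsilyl trifluoromethanesulfonate, CC(C)[Si](OS(=O)(=O)C(F)(F)F)(C(C)C)C(C)C
Why: Soft enolisation with a silyl triflate and an amine (silyl enol ether formation) can only occur at the acetyl methyl group, and the TIPS group is chosen over a smaller silyl group because the dienol ether should then survive chromatography and the Lewis-acidic key step and O5 and O7 end up with the same protecting group.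

Step 5
Reactants: 11 (R)-(+)-limonene
Product: 13 (3R)-6-oxo-3-(prop-1-en-2-yl)heptanal, via limonene 1,2-oxide 12 (not isolated)
Conditions: mCPBA (1.0 equiv), CH2Cl2, 0 °C; then H5IO6, THF–H2O, 0 °C → rt
Reagents that add atoms: 3-chloroperbenzoic acid (mCPBA), O=C(OO)c1cccc(Cl)c1; water, O
Why: Prilezhaev epoxidation prefers the electron-richer trisubstituted ring alkene over the isopropenyl group, and periodic acid hydrolyses the epoxide and cleaves the glycol (Malaprade cleavage) without touching the stereocentre, which keeps the (R) configuration of limonene.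

Step 6
Reactants: 13 (3R)-6-oxo-3-(prop-1-en-2-yl)heptanal
Product: 14 (3R)-6-oxo-3-(prop-1-en-2-yl)heptanoic acid
Conditions: NaClO2, NaH2PO4, 2-methylbut-2-ene (excess), t-BuOH–H2O, 0 °C → rt
Reagents that add atoms: sodium chlorite, [Na+].[O-]Cl=O
Why: Pinnick oxidation converts the aldehyde into the acid under buffered conditions that leave the methyl ketone and, with the alkene scavenger in excess, the isopropenyl group alone and avoid base-induced intramolecular aldol condensation.

Step 7
Reactants: 14 (3R)-6-oxo-3-(prop-1-en-2-yl)heptanoic acid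
Product: 15 (3R)-6-hydroxy-6-methyl-3-(prop-1-en-2-yl)heptanoic acid
Conditions: MeMgBr (3.5 equiv), THF, −40 → 0 °C; then 1 M HCl to pH 3, 0 °C
Reagents that add atoms: methylmagnesium bromide, C[Mg]Br
Why: In this Grignard addition the first equivalent forms a magnesium carboxylate that resists further attack, so the reagent adds only to the methyl ketone and gives a tertiary carbinol that bears two methyl groups and is therefore not a stereocentre.

Step 8
Reactants: 15 (3R)-6-hydroxy-6-methyl-3-(prop-1-en-2-yl)heptanoic acid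
Product: 16 methyl (3R)-6-hydroxy-6-methyl-3-(prop-1-en-2-yl)heptanoate
Conditions: MeI, K2CO3, DMF, rt
Reagents that add atoms: iodomethane, CI
Why: SN2 O-alkylation of the carboxylate gives the methyl ester needed for homologation, while the tertiary alcohol is not alkylated under carbonate conditions.

Step 9
Reactants: 16 methyl (3R)-6-hydroxy-6-methyl-3-(prop-1-en-2-yl)heptanoate
Product: 17 methyl (3R)-6-methyl-3-(prop-1-en-2-yl)-6-[(triethylsilyl)oxy]heptanoate
Conditions: TESOTf, 2,6-lutidine, CH2Cl2, −78 → 0 °C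
Reagents that add atoms: triethylsilyl trifluoromethanesulfonate, CC[Si](CC)(CC)OS(=O)(=O)C(F)(F)F
Why: Silylation of a hindered tertiary alcohol with a silyl triflate and 2,6-lutidine masks the only acidic proton before the organolithium step and keeps the alcohol from adding to the ynol ether later.

Step 10
Reactants: 17 methyl (3R)-6-methyl-3-(prop-1-en-2-yl)-6-[(triethylsilyl)oxy]heptanoate
Product: 20 (4R)-7-methyl-4-(prop-1-en-2-yl)-7-[(triethylsilyl)oxy]-1-[(triisopropylsilyl)oxy]oct-1-yne, via dibromomethyl ketone enolate 18 (not isolated), via lithium ynolate 19 (not isolated)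
Conditions: CH2Br2, lithium 2,2,6,6-tetramethylpiperidide, THF, −78 °C; then LiN(SiMe3)2; n-BuLi, −78 → 0 °C; then TIPSCl, −78 °C → rt
Reagents that add atoms: dibromomethane, BrCBr; chlorotriisopropylsilane, CC(C)[Si](Cl)(C(C)C)C(C)C
Why: In this Kowalski ester homologation stopped at the ynolate, dibromomethyllithium adds to the ester, bromine–lithium exchange gives a carbenoid whose alkyl group shifts (Fritsch–Buttenberg–Wiechell-type 1,2-migration) onto the dibromomethane-derived carbon, so that this carbon becomes C8 and the former ester carbon becomes C7, and the bulky silyl chloride silylates the ynolate on oxygen while the remote stereocentre is untouched.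

Step 11
Reactants: 10 2-[2,4-bis(methoxymethoxy)phenyl]-5-{1-[(triisopropylsilyl)oxy]ethenyl}-4H-pyran-4-one; 20 (4R)-7-methyl-4-(prop-1-en-2-yl)-7-[(triethylsilyl)oxy]-1-[(triisopropylsilyl)oxy]oct-1-yne
Product: 22 2-[2,4-bis(methoxymethoxy)phenyl]-8-{(2R)-5-methyl-2-(prop-1-en-2-yl)-5-[(triethylsilyl)oxy]hexyl}-5,7-bis[(triisopropylsilyl)oxy]-4H-chromen-4-one, via 6,8a-dihydroflavone 21 (not isolated)
Conditions: AgNTf2 (10 mol %), 2,6-di-tert-butyl-4-methylpyridine (20 mol %), 4 Å MS, CH2Cl2, −40 °C → rt; then DDQ (1.5 equiv), 0 °C → rt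
Reagents that add atoms: none
Why: Proposed new method: AgNTf2 (monovalent silver) is expected to trigger, as in its known conjugate additions of siloxyalkynes to enones, attack of the alkyl-bearing alkyne carbon (future C8) on the pyranone β-carbon (future C8a), which gives a silyl ketenium at C7 and a dienolate that extends over C4a and C5 to the terminal CH2 of the enol ether (future C6). Bond formation between C6 and C7 then closes ring A as a six-membered ring (attack of C6 on the ketenium carbon, exo with respect to the C7=O bond that is consumed; overall a polarity-matched formal [4+2] cycloaddition of the C6=C5–C4a=C8a diene with the C7≡C8 alkyne, asynchronous or stepwise), and DDQ removes the doubly allylic, oxygen-bearing C8a–H as hydride and a C6 proton to aromatise the cyclohexa-1,4-diene 21. The closest known reaction types are the [4+2] additions of enamines and ynamines to 3-vinylchromones, which give xanthones, and the silver-catalysed [2+2] additions of siloxyalkynes to enones. The only new stereocentre, C8a of 21, is not controlled and is erased by the aromatisation, while the side-chain stereocentre is remote and untouched. The step needs regioselectivity, which the matched donor (C8, C6) and acceptor (C8a, C7) termini of both partners provide, and six-membered closure in preference to closure at C4a (cyclobutene) or at the carbonyl oxygen, which the unhindered, more nucleophilic terminal C6 of the silyl enol ether and the reversibility of the other closures under silver catalysis should secure. The hindered pyridine scavenges traces of HNTf2 so that the enol ether, the MOM and TES groups and the C8a–O1 bond of 21 survive until DDQ is added.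

Step 12
Reactants: 22 2-[2,4-bis(methoxymethoxy)phenyl]-8-{(2R)-5-methyl-2-(prop-1-en-2-yl)-5-[(triethylsilyl)oxy]hexyl}-5,7-bis[(triisopropylsilyl)oxy]-4H-chromen-4-one
Product: 25 2-[2,4-bis(methoxymethoxy)phenyl]-3-hydroxy-8-{(2R)-5-methyl-2-(prop-1-en-2-yl)-5-[(triethylsilyl)oxy]hexyl}-5,7-bis[(triisopropylsilyl)oxy]-4H-chromen-4-one, via 3-lithioflavone 23 (not isolated), via dimethyl flavon-3-ylboronate 24 (not isolated)
Conditions: LiN(i-Pr)2 (2 equiv), THF, −78 °C; B(OMe)3, −78 → 0 °C; then AcOH, 30% H2O2, 0 °C → rt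
Reagents that add atoms: hydrogen peroxide, OO
Why: C3 lithiation of a flavone with lithium amide base (the C3–H lies between the carbonyl group and the 2-aryl group), borylation and oxidative C–B to C–O conversion is the established flavone-to-flavonol sequence, and the acetic acid buffer protects the aryl silyl ethers while the isopropenyl group is inert to hydrogen peroxide in the absence of a peracid.

Step 13
Reactants: 25 2-[2,4-bis(methoxymethoxy)phenyl]-3-hydroxy-8-{(2R)-5-methyl-2-(prop-1-en-2-yl)-5-[(triethylsilyl)oxy]hexyl}-5,7-bis[(triisopropylsilyl)oxy]-4H-chromen-4-one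
Product: 27 kushenol G, via 5,7-bis-O-TIPS kushenol G 26 (not isolated)
Conditions: HCl (1.25 M in MeOH), THF, 0 °C → rt; evaporate; then KHF2, MeOH, rt
Reagents that add atoms: none
Why: Acid-catalysed acetal methanolysis removes both MOM ethers and the TES ether while the robust aryl TIPS ether still blocks O7, so that the neighbouring isopropenyl group cannot close a chroman ring under acid, and mildly acidic fluoride then cleaves the two aryl silyl ethers without exposing the polyphenol to base.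

Compound list
1 | acetylacetone (pentane-2,4-dione) | CC(=O)CC(C)=O | starting material
2 | N,N-dimethylformamide dimethyl acetal | COC(OC)N(C)C | starting material
3 | 3-[(dimethylamino)methylidene]pentane-2,4-dione | CC(=O)C(=CN(C)C)C(C)=O | intermediate
4 | 2,4-dihydroxybenzoic acid | O=C(O)c1ccc(O)cc1O | starting material
5 | methoxymethyl 2,4-bis(methoxymethoxy)benzoate (not isolated) | COCOC(=O)c1ccc(OCOC)cc1OCOC | intermediate
6 | 2,4-bis(methoxymethoxy)benzoic acid | OC(=O)c1ccc(OCOC)cc1OCOC | intermediate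
7 | 2,4-bis(methoxymethoxy)benzoyl chloride (not isolated) | ClC(=O)c1ccc(OCOC)cc1OCOC | intermediate
8 | 1-[2,4-bis(methoxymethoxy)phenyl]-4-[(dimethylamino)methylidene]hexane-1,3,5-trione (not isolated) | CC(=O)C(=CN(C)C)C(=O)CC(=O)c1ccc(OCOC)cc1OCOC | intermediate
9 | 5-acetyl-2-[2,4-bis(methoxymethoxy)phenyl]-4H-pyran-4-one | CC(=O)c1coc(-c2ccc(OCOC)cc2OCOC)cc1=O | intermediate
10 | 2-[2,4-bis(methoxymethoxy)phenyl]-5-{1-[(triisopropylsilyl)oxy]ethenyl}-4H-pyran-4-one | C=C(O[Si](C(C)C)(C(C)C)C(C)C)c1coc(-c2ccc(OCOC)cc2OCOC)cc1=O | intermediate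
11 | (R)-(+)-limonene | CC1=CC[C@@H](CC1)C(C)=C | starting material
12 | (4R)-limonene 1,2-oxide, cis/trans mixture (not isolated) | CC12OC1C[C@@H](CC2)C(C)=C | intermediate
13 | (3R)-6-oxo-3-(prop-1-en-2-yl)heptanal | O=CC[C@@H](CCC(C)=O)C(C)=C | intermediate
14 | (3R)-6-oxo-3-(prop-1-en-2-yl)heptanoic acid | OC(=O)C[C@@H](CCC(C)=O)C(C)=C | intermediate
15 | (3R)-6-hydroxy-6-methyl-3-(prop-1-en-2-yl)heptanoic acid | OC(=O)C[C@@H](CCC(C)(C)O)C(C)=C | intermediate
16 | methyl (3R)-6-hydroxy-6-methyl-3-(prop-1-en-2-yl)heptanoate | COC(=O)C[C@@H](CCC(C)(C)O)C(C)=C | intermediate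
17 | methyl (3R)-6-methyl-3-(prop-1-en-2-yl)-6-[(triethylsilyl)oxy]heptanoate | COC(=O)C[C@@H](CCC(C)(C)O[Si](CC)(CC)CC)C(C)=C | intermediate
18 | (4R)-1,1-dibromo-7-methyl-4-(prop-1-en-2-yl)-7-[(triethylsilyl)oxy]octan-2-one, present as its lithium enolate (not isolated) | BrC(Br)C(=O)C[C@@H](CCC(C)(C)O[Si](CC)(CC)CC)C(C)=C | intermediate
19 | lithium (4R)-7-methyl-4-(prop-1-en-2-yl)-7-[(triethylsilyl)oxy]oct-1-yn-1-olate (not isolated) | [Li+].[O-]C#CC[C@@H](CCC(C)(C)O[Si](CC)(CC)CC)C(C)=C | intermediate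
20 | (4R)-7-methyl-4-(prop-1-en-2-yl)-7-[(triethylsilyl)oxy]-1-[(triisopropylsilyl)oxy]oct-1-yne | C=C(C)[C@H](CCC(C)(C)O[Si](CC)(CC)CC)CC#CO[Si](C(C)C)(C(C)C)C(C)C | intermediate
21 | 2-[2,4-bis(methoxymethoxy)phenyl]-8-{(2R)-5-methyl-2-(prop-1-en-2-yl)-5-[(triethylsilyl)oxy]hexyl}-5,7-bis[(triisopropylsilyl)oxy]-6,8a-dihydro-4H-chromen-4-one, both C8a epimers (not isolated) | C=C(C)[C@H](CCC(C)(C)O[Si](CC)(CC)CC)CC1=C(O[Si](C(C)C)(C(C)C)C(C)C)CC(O[Si](C(C)C)(C(C)C)C(C)C)=C2C(=O)C=C(c3ccc(OCOC)cc3OCOC)OC12 | intermediate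
22 | 2-[2,4-bis(methoxymethoxy)phenyl]-8-{(2R)-5-methyl-2-(prop-1-en-2-yl)-5-[(triethylsilyl)oxy]hexyl}-5,7-bis[(triisopropylsilyl)oxy]-4H-chromen-4-one | C=C(C)[C@H](CCC(C)(C)O[Si](CC)(CC)CC)Cc1c(O[Si](C(C)C)(C(C)C)C(C)C)cc(O[Si](C(C)C)(C(C)C)C(C)C)c2c(=O)cc(-c3ccc(OCOC)cc3OCOC)oc12 | intermediate
23 | 3-lithio derivative of 22 (not isolated) | C=C(C)[C@H](CCC(C)(C)O[Si](CC)(CC)CC)Cc1c(O[Si](C(C)C)(C(C)C)C(C)C)cc(O[Si](C(C)C)(C(C)C)C(C)C)c2c(=O)c([Li])c(-c3ccc(OCOC)cc3OCOC)oc12 | intermediate
24 | dimethyl boronate at C3 of 22 (not isolated) | C=C(C)[C@H](CCC(C)(C)O[Si](CC)(CC)CC)Cc1c(O[Si](C(C)C)(C(C)C)C(C)C)cc(O[Si](C(C)C)(C(C)C)C(C)C)c2c(=O)c(B(OC)OC)c(-c3ccc(OCOC)cc3OCOC)oc12 | intermediate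
25 | 2-[2,4-bis(methoxymethoxy)phenyl]-3-hydroxy-8-{(2R)-5-methyl-2-(prop-1-en-2-yl)-5-[(triethylsilyl)oxy]hexyl}-5,7-bis[(triisopropylsilyl)oxy]-4H-chromen-4-one | C=C(C)[C@H](CCC(C)(C)O[Si](CC)(CC)CC)Cc1c(O[Si](C(C)C)(C(C)C)C(C)C)cc(O[Si](C(C)C)(C(C)C)C(C)C)c2c(=O)c(O)c(-c3ccc(OCOC)cc3OCOC)oc12 | intermediate
26 | 2-(2,4-dihydroxyphenyl)-3-hydroxy-8-[(2R)-5-hydroxy-5-methyl-2-(prop-1-en-2-yl)hexyl]-5,7-bis[(triisopropylsilyl)oxy]-4H-chromen-4-one (not isolated) | C=C(C)[C@H](CCC(C)(C)O)Cc1c(O[Si](C(C)C)(C(C)C)C(C)C)cc(O[Si](C(C)C)(C(C)C)C(C)C)c2c(=O)c(O)c(-c3ccc(O)cc3O)oc12 | intermediate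
27 | kushenol G, 2-(2,4-dihydroxyphenyl)-3,5,7-trihydroxy-8-[(2R)-5-hydroxy-5-methyl-2-(prop-1-en-2-yl)hexyl]-4H-chromen-4-one | C=C(C)[C@H](CCC(C)(C)O)Cc1c(O)cc(O)c2c(=O)c(O)c(-c3ccc(O)cc3O)oc12 | target

Total step count: 13 (pyranone branch steps 1–4, limonene branch steps 5–10, union and endgame steps 11–13).
Longest linear sequence: 9 steps (steps 5–13, from (R)-limonene).

Steps most likely to fail

Step 11. After the first C–C bond the zwitterion may close at C4a (four-membered ring) or at the carbonyl oxygen instead of at C6. The ynol ether may also be protodesilylated before it adds, or the C8a–O1 bond of the dihydro adduct may be lost by elimination before DDQ acts. The fallback is a stepwise anionic annulation that forms the same two bonds with known reaction types; it sets out from 20 and 9 and returns at 22.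
- KF in MeOH converts 20 through its ynolate and ketene into methyl (4R)-7-methyl-4-(prop-1-en-2-yl)-7-[(triethylsilyl)oxy]octanoate F1.
- LiN(i-Pr)2 and then TBSCl (THF, −78 °C) give the ketene silyl acetal tert-butyl{[(4R)-1-methoxy-7-methyl-4-(prop-1-en-2-yl)-7-[(triethylsilyl)oxy]oct-1-en-1-yl]oxy}dimethylsilane F2.
- TBSOTf-promoted Mukaiyama–Michael addition of F2 to 9 (2,6-lutidine, CH2Cl2, −78 °C) forms C8–C8a and gives methyl (4R)-2-{3-acetyl-6-[2,4-bis(methoxymethoxy)phenyl]-4-[(tert-butyldimethylsilyl)oxy]-2H-pyran-2-yl}-7-methyl-4-(prop-1-en-2-yl)-7-[(triethylsilyl)oxy]octanoate F3, a diastereomer mixture at the two new centres.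
- Dieckmann condensation of the acetyl methyl group onto the ester (LiN(SiMe3)2, THF, −78 → 0 °C) forms C6–C7. It is run on the silyl enol ether so that no enolisable β-alkoxy ketone can open the pyran ring, and gives 2-[2,4-bis(methoxymethoxy)phenyl]-4-[(tert-butyldimethylsilyl)oxy]-8-{(2R)-5-methyl-2-(prop-1-en-2-yl)-5-[(triethylsilyl)oxy]hexyl}-8,8a-dihydro-5H-chromene-5,7(6H)-dione F4.
- DDQ removes the C8a hydride with loss of the silyl group, and tautomerisation gives 2-[2,4-bis(methoxymethoxy)phenyl]-5,7-dihydroxy-8-{(2R)-5-methyl-2-(prop-1-en-2-yl)-5-[(triethylsilyl)oxy]hexyl}-4H-chromen-4-one F5.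
- TIPSOTf and 2,6-lutidine silylate both phenols of F5 and return to the route at 22.

Step 12. The lithium amide may deprotonate or add elsewhere (C6–H between the two silyloxy groups, the position next to the MOM ethers, conjugate addition at C2), a silyl group may migrate, or the C–B oxidation may stay incomplete. The fallback installs the C3 oxygen on the pyranone before the fragment union, so that no organolithium step follows the key step; it sets out from 9 and returns at 26.
- Dimethyldioxirane in acetone epoxidises the aryl-substituted C2=C3 bond of 9 (the known dioxirane route from flavones to flavonols, here run before the isopropenyl group is present) to give 4-acetyl-1-[2,4-bis(methoxymethoxy)phenyl]-2,7-dioxabicyclo[4.1.0]hept-3-en-5-one F6.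
- Catalytic TsOH isomerises F6 to 5-acetyl-2-[2,4-bis(methoxymethoxy)phenyl]-3-hydroxy-4H-pyran-4-one F7.
- MOMCl and i-Pr2NEt give 5-acetyl-2-[2,4-bis(methoxymethoxy)phenyl]-3-(methoxymethoxy)-4H-pyran-4-one F8.
- TIPSOTf and Et3N give 2-[2,4-bis(methoxymethoxy)phenyl]-3-(methoxymethoxy)-5-{1-[(triisopropylsilyl)oxy]ethenyl}-4H-pyran-4-one F9.
- The conditions of step 11 with 20 give 2-[2,4-bis(methoxymethoxy)phenyl]-3-(methoxymethoxy)-8-{(2R)-5-methyl-2-(prop-1-en-2-yl)-5-[(triethylsilyl)oxy]hexyl}-5,7-bis[(triisopropylsilyl)oxy]-6,8a-dihydro-4H-chromen-4-one F10, and after DDQ 2-[2,4-bis(methoxymethoxy)phenyl]-3-(methoxymethoxy)-8-{(2R)-5-methyl-2-(prop-1-en-2-yl)-5-[(triethylsilyl)oxy]hexyl}-5,7-bis[(triisopropylsilyl)oxy]-4H-chromen-4-one F11.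
- The acid stage of step 13 removes the three MOM groups and the TES group of F11 and returns to the route at 26.

Step 10. The carbenoid rearrangement may stay incomplete, the ynolate may be silylated on carbon to give a silylketene, or the sensitive ynol ether may be hydrolysed during isolation. The fallback oxidises an acetylide instead of homologating the ester; it sets out from 17 and returns at 20.
- (i-Bu)2AlH (CH2Cl2, −78 °C) reduces the ester to (3R)-6-methyl-3-(prop-1-en-2-yl)-6-[(triethylsilyl)oxy]heptanal F12.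
- The Ohira–Bestmann reagent with K2CO3 in MeOH gives triethyl{[(5R)-2-methyl-5-(prop-1-en-2-yl)oct-7-yn-2-yl]oxy}silane F13.
- n-BuLi, then LiOO-t-Bu (from t-BuOOH and LiN(SiMe3)2) oxidises the lithium acetylide to the ynolate, and TIPSOTf silylates it on oxygen to give 20.
- In this variant the former aldehyde carbon becomes C8 and the carbon delivered by the diazophosphonate becomes C7.

Further compounds
F1 | step 11 | methyl (4R)-7-methyl-4-(prop-1-en-2-yl)-7-[(triethylsilyl)oxy]octanoate | COC(=O)CC[C@@H](CCC(C)(C)O[Si](CC)(CC)CC)C(C)=C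
F2 | step 11 | tert-butyl{[(4R)-1-methoxy-7-methyl-4-(prop-1-en-2-yl)-7-[(triethylsilyl)oxy]oct-1-en-1-yl]oxy}dimethylsilane | COC(O[Si](C)(C)C(C)(C)C)=CC[C@@H](CCC(C)(C)O[Si](CC)(CC)CC)C(C)=C
F3 | step 11 | methyl (4R)-2-{3-acetyl-6-[2,4-bis(methoxymethoxy)phenyl]-4-[(tert-butyldimethylsilyl)oxy]-2H-pyran-2-yl}-7-methyl-4-(prop-1-en-2-yl)-7-[(triethylsilyl)oxy]octanoate | COC(=O)C(C[C@@H](CCC(C)(C)O[Si](CC)(CC)CC)C(C)=C)C1OC(c2ccc(OCOC)cc2OCOC)=CC(O[Si](C)(C)C(C)(C)C)=C1C(C)=O
F4 | step 11 | 2-[2,4-bis(methoxymethoxy)phenyl]-4-[(tert-butyldimethylsilyl)oxy]-8-{(2R)-5-methyl-2-(prop-1-en-2-yl)-5-[(triethylsilyl)oxy]hexyl}-8,8a-dihydro-5H-chromene-5,7(6H)-dione | C=C(C)[C@H](CCC(C)(C)O[Si](CC)(CC)CC)CC1C(=O)CC(=O)C2=C(O[Si](C)(C)C(C)(C)C)C=C(c3ccc(OCOC)cc3OCOC)OC12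
F5 | step 11 | 2-[2,4-bis(methoxymethoxy)phenyl]-5,7-dihydroxy-8-{(2R)-5-methyl-2-(prop-1-en-2-yl)-5-[(triethylsilyl)oxy]hexyl}-4H-chromen-4-one | C=C(C)[C@H](CCC(C)(C)O[Si](CC)(CC)CC)Cc1c(O)cc(O)c2c(=O)cc(-c3ccc(OCOC)cc3OCOC)oc12
F6 | step 12 | 4-acetyl-1-[2,4-bis(methoxymethoxy)phenyl]-2,7-dioxabicyclo[4.1.0]hept-3-en-5-one (racemic) | CC(=O)C1=COC2(c3ccc(OCOC)cc3OCOC)OC2C1=O
F7 | step 12 | 5-acetyl-2-[2,4-bis(methoxymethoxy)phenyl]-3-hydroxy-4H-pyran-4-one | CC(=O)c1coc(-c2ccc(OCOC)cc2OCOC)c(O)c1=O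
F8 | step 12 | 5-acetyl-2-[2,4-bis(methoxymethoxy)phenyl]-3-(methoxymethoxy)-4H-pyran-4-one | CC(=O)c1coc(-c2ccc(OCOC)cc2OCOC)c(OCOC)c1=O
F9 | step 12 | 2-[2,4-bis(methoxymethoxy)phenyl]-3-(methoxymethoxy)-5-{1-[(triisopropylsilyl)oxy]ethenyl}-4H-pyran-4-one | C=C(O[Si](C(C)C)(C(C)C)C(C)C)c1coc(-c2ccc(OCOC)cc2OCOC)c(OCOC)c1=O
F10 | step 12 | 2-[2,4-bis(methoxymethoxy)phenyl]-3-(methoxymethoxy)-8-{(2R)-5-methyl-2-(prop-1-en-2-yl)-5-[(triethylsilyl)oxy]hexyl}-5,7-bis[(triisopropylsilyl)oxy]-6,8a-dihydro-4H-chromen-4-one | C=C(C)[C@H](CCC(C)(C)O[Si](CC)(CC)CC)CC1=C(O[Si](C(C)C)(C(C)C)C(C)C)CC(O[Si](C(C)C)(C(C)C)C(C)C)=C2C(=O)C(OCOC)=C(c3ccc(OCOC)cc3OCOC)OC12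
F11 | step 12 | 2-[2,4-bis(methoxymethoxy)phenyl]-3-(methoxymethoxy)-8-{(2R)-5-methyl-2-(prop-1-en-2-yl)-5-[(triethylsilyl)oxy]hexyl}-5,7-bis[(triisopropylsilyl)oxy]-4H-chromen-4-one | C=C(C)[C@H](CCC(C)(C)O[Si](CC)(CC)CC)Cc1c(O[Si](C(C)C)(C(C)C)C(C)C)cc(O[Si](C(C)C)(C(C)C)C(C)C)c2c(=O)c(OCOC)c(-c3ccc(OCOC)cc3OCOC)oc12
F12 | step 10 | (3R)-6-methyl-3-(prop-1-en-2-yl)-6-[(triethylsilyl)oxy]heptanal | O=CC[C@@H](CCC(C)(C)O[Si](CC)(CC)CC)C(C)=C
F13 | step 10 | triethyl{[(5R)-2-methyl-5-(prop-1-en-2-yl)oct-7-yn-2-yl]oxy}silane | C#CC[C@@H](CCC(C)(C)O[Si](CC)(CC)CC)C(C)=C
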